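The C50 skeleton has a C2 axis through the midpoint of C15=C15′. Its only stereocentres (C2 and C2′, both R) lie in the two identical trimethylcyclohexene rings. The heptaene C9–C9′ between the rings is achiral and centrosymmetric, so the sp2–sp2 single bonds C8–C9 and C8′–C9′ (vinyl CH next to ring carbon C6, joined to a methyl-bearing chain carbon) are homotopic.
Cuts: C8–C9 and C8′–C9′ (two-fold Stille coupling) give two copies of the C16 dienylstannane 16 and the C18 heptaenyl diiodide 25. Cutting 25 at C11=C12 and C11′=C12′ (double HWE) gives the C10 dialdehyde 22 and two C4 iodophosphonates 21.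
16 is cut at C6–C7 (enol triflate + distannylethene), at the side-chain C=C (Wittig), at C5–CH3 (enolate methylation) and at C4–C5 (aldol). This leads back to camphor.
Forward: camphor oxime is fragmented to a cyclopentene, which ozone opens and an aldol re-closes as the six-membered ring. Methyl, triflate, side chain and C7–C8 follow, and the chain is joined last (ring + heptaene + ring in one flask) with both hydroxyl groups free.
Stereochemistry: C2/C2′ are C4 of natural (+)-camphor and are never touched. Alkene geometry comes from the stabilised ylide (side chain), the (E)-distannane (C7=C8), syn-hydrozirconation (C9=C10), HWE (C11=C12), dialdehyde 22 (C13=C14, C15=C15′) and stereoretentive couplings.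
Key step: step 14

Remark: carotenoid numbering is used (ring C1–C6, chain C7–C15, primes for the second half). The methyl-bearing centre created in step 4 is left undefined because both epimers converge in step 5. All polyene work is assumed to be done under argon in dim light.

Step 1
Reactants: 1 (1R,4R)-camphor (E)-oxime
Product: 3 [(1R)-2,2,3-trimethylcyclopent-3-en-1-yl]acetonitrile, via oxime tosylate 2 (not isolated)
Conditions: TsCl, pyridine, 0 °C to 50 °C
Reagents that add atoms: none
Why: Beckmann fragmentation: the oxime tosylate ionises with cleavage of the antiperiplanar C1–C2 bond because a tertiary cation is released, loss of a ring proton gives the trisubstituted cyclopentene, and camphor C4 (the future C2 of the target) is a spectator whose configuration is carried over unchanged.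

Step 2
Reactants: 3 [(1R)-2,2,3-trimethylcyclopent-3-en-1-yl]acetonitrile
Product: 5 (3S)-4,4-dimethyl-5-oxo-3-(2-oxoethyl)hexanenitrile, via secondary ozonide 4 (not isolated)
Conditions: O3, CH2Cl2, −78 °C; Me2S, −78 °C to rt
Reagents that add atoms: ozone, [O-][O+]=O
Why: Ozonolysis with reductive work-up cleaves the only C=C bond to the 1,5-keto aldehyde, the nitrile being inert to ozone and the stereocentre lying β to all three acceptor groups so that it cannot enolise (the descriptor changes only through CIP priorities).

Step 3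
Reactants: 5 (3S)-4,4-dimethyl-5-oxo-3-(2-oxoethyl)hexanenitrile
Product: 7 [(1R)-2,2-dimethyl-3-oxocyclohex-4-en-1-yl]acetonitrile, via aldol adduct 6 (not isolated)
Conditions: KOH (cat.), MeOH, 0 °C to rt, dilute
Reagents that add atoms: none
Why: Intramolecular aldol condensation: the ketone can enolise only towards its methyl group (the other α-carbon is quaternary) and its 6-(enolexo)-exo-trig attack on the aldehyde is the only closure that avoids a four-membered ring, so that after E1cB loss of water a single cyclohexenone should result in which the former acetyl methyl carbon has become ring carbon C5.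

Step 4
Reactants: 7 [(1R)-2,2-dimethyl-3-oxocyclohex-4-en-1-yl]acetonitrile
Product: 9 [(1R,4RS)-2,2,4-trimethyl-3-oxocyclohexyl]acetonitrile, via lithium enolate 8 (not isolated)
Conditions: L-Selectride, THF, −78 °C; MeI, DMPU, −78 °C to rt; non-oxidative work-up
Reagents that add atoms: iodomethane, CI
Why: Conjugate reduction with in situ enolate alkylation: the bulky borohydride should add hydride 1,4 to the β-unsubstituted enone, whose carbonyl is shielded by the neighbouring quaternary carbon, and the regiodefined enolate is C-methylated by MeI, the new centre (C5) forming as an epimer mixture that is of no consequence because it becomes sp2 in step 5.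

Step 5
Reactants: 9 [(1R,4RS)-2,2,4-trimethyl-3-oxocyclohexyl]acetonitrile
Product: 11 (5R)-5-(cyanomethyl)-2,6,6-trimethylcyclohex-1-en-1-yl trifluoromethanesulfonate, via potassium enolate 10 (not isolated)
Conditions: KHMDS, THF, −78 °C to 0 °C; PhNTf2, −78 °C to rt
Reagents that add atoms: N-phenylbis(trifluoromethanesulfonimide), O=S(=O)(N(c1ccccc1)S(=O)(=O)C(F)(F)F)C(F)(F)F
Why: Enol triflate formation by O-sulfonylation of a ketone enolate: only one α-hydrogen is available so that only the tetrasubstituted C5=C6 enolate can form, and the silazide base is too weak to metalate the alkyl nitrile to a significant extent.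

Step 6
Reactants: 11 (5R)-5-(cyanomethyl)-2,6,6-trimethylcyclohex-1-en-1-yl trifluoromethanesulfonate
Product: 13 (5R)-2,6,6-trimethyl-5-(2-oxoethyl)cyclohex-1-en-1-yl trifluoromethanesulfonate, via N-aluminoimine 12 (not isolated)
Conditions: DIBAL-H (1.1 equiv), toluene, −78 °C; 1 M HCl, 0 °C
Reagents that add atoms: water, O
Why: Partial reduction of a nitrile with DIBAL-H stops at the N-aluminoimine, which is hydrolysed to the aldehyde on acidic work-up, while the alkenyl triflate is inert to the hydride at low temperature.

Step 7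
Reactants: 13 (5R)-2,6,6-trimethyl-5-(2-oxoethyl)cyclohex-1-en-1-yl trifluoromethanesulfonate
Product: 14 ethyl (2E)-2-methyl-4-[(1R)-2,2,4-trimethyl-3-(trifluoromethylsulfonyloxy)cyclohex-3-en-1-yl]but-2-enoate
Conditions: Ph3P=C(CH3)CO2Et, CH2Cl2, rt to 40 °C
Reagents that add atoms: ethyl 2-(triphenylphosphoranylidene)propanoate, CCOC(=O)C(C)=P(c1ccccc1)(c1ccccc1)c1ccccc1
Why: Wittig olefination with a stabilised α-methyl ylide, which reacts with unbranched aliphatic aldehydes under product-like control and should give the (E)-trisubstituted enoate that carries all five carbons of the side chain.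

Step 8
Reactants: 14 ethyl (2E)-2-methyl-4-[(1R)-2,2,4-trimethyl-3-(trifluoromethylsulfonyloxy)cyclohex-3-en-1-yl]but-2-enoate
Product: 15 (5R)-5-[(2E)-4-hydroxy-3-methylbut-2-en-1-yl]-2,6,6-trimethylcyclohex-1-en-1-yl trifluoromethanesulfonate
Conditions: DIBAL-H (2.5 equiv), CH2Cl2, −78 °C; aq. Rochelle salt
Reagents that add atoms: none
Why: 1,2-Reduction of the enoate with DIBAL-H gives the (E)-allylic alcohol without touching the C=C geometry or the triflate.

Step 9
Reactants: 15 (5R)-5-[(2E)-4-hydroxy-3-methylbut-2-en-1-yl]-2,6,6-trimethylcyclohex-1-en-1-yl trifluoromethanesulfonate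
Product: 16 (2E)-2-methyl-4-{(1R)-2,2,4-trimethyl-3-[(E)-2-(tributylstannyl)ethenyl]cyclohex-3-en-1-yl}but-2-en-1-ol
Conditions: (E)-Bu3SnCH=CHSnBu3 (3 equiv), Pd2(dba)3·CHCl3 (cat.), AsPh3 (cat.), LiCl, NMP, 60 °C; chromatography on Et3N-deactivated silica
Reagents that add atoms: (E)-1,2-bis(tributylstannyl)ethene, CCCC[Sn](CCCC)(CCCC)/C=C/[Sn](CCCC)(CCCC)CCCC
Why: Stille coupling of an alkenyl triflate with an alkenylstannane, known for the parent 2,6,6-trimethylcyclohexenyl triflate with the weakly donating AsPh3 in a polar solvent, in which the excess of the symmetrical distannane suppresses a second coupling and the E geometry of the reagent is retained in C7=C8.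

Step 10
Reactants: 17 but-2-yn-1-ol
Product: 19 (2E)-3-iodobut-2-en-1-ol, via alkenylzirconocene alkoxide 18 (not isolated)
Conditions: Cp2Zr(H)Cl (2.3 equiv), THF, 0 °C to rt, dark; I2, −78 °C to 0 °C
Reagents that add atoms: iodine, II
Why: Hydrozirconation–iodinolysis: the first equivalent of Cp2Zr(H)Cl forms the zirconium alkoxide, the second adds H–Zr syn across the alkyne with zirconium at the less hindered methyl-bearing carbon remote from the alkoxide, and iodine cleaves the C–Zr bond with retention, which sets the future C9=C10 geometry.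

Step 11
Reactants: 19 (2E)-3-iodobut-2-en-1-ol
Product: 20 (2E)-1-bromo-3-iodobut-2-ene
Conditions: PBr3, Et2O, 0 °C, dark
Reagents that add atoms: phosphorus tribromide, BrP(Br)Br
Why: SN2 displacement of the activated primary allylic alcohol (as its phosphite ester) by bromide, which leaves the alkenyl iodide and its geometry untouched.

Step 12
Reactants: 20 (2E)-1-bromo-3-iodobut-2-ene
Product: 21 diethyl [(2E)-3-iodobut-2-en-1-yl]phosphonate
Conditions: P(OEt)3, neat, 100 °C
Reagents that add atoms: triethyl phosphite, CCOP(OCC)OCC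
Why: Michaelis–Arbuzov reaction at the primary allylic bromide, the alkenyl iodide being inert to the phosphite in the absence of a transition metal.

Step 13
Reactants: 21 diethyl [(2E)-3-iodobut-2-en-1-yl]phosphonate (two molecules) and 22 (2E,4E,6E)-2,7-dimethylocta-2,4,6-trienedial
Product: 25 (2E,4E,6E,8E,10E,12E,14E)-2,15-diiodo-6,11-dimethylhexadeca-2,4,6,8,10,12,14-heptaene, via sodium phosphonate carbanion 23 (not isolated), via iodopentaenal 24 (not isolated)
Conditions: 21 (2.3 equiv), NaHMDS, THF, −78 °C; then 22, −78 °C to 0 °C, dark; crystallisation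
Reagents that add atoms: none
Why: Two-directional Horner–Wadsworth–Emmons olefination: the allylic phosphonate carbanion attacks both homotopic aldehyde groups through its α-carbon and the reversible addition to a conjugated aldehyde should favour the E alkenes C11=C12 and C11′=C12′, a non-nucleophilic amide base being chosen to avoid halogen–metal exchange.

Step 14
Reactants: 16 (2E)-2-methyl-4-{(1R)-2,2,4-trimethyl-3-[(E)-2-(tributylstannyl)ethenyl]cyclohex-3-en-1-yl}but-2-en-1-ol (two molecules) and 25 (2E,4E,6E,8E,10E,12E,14E)-2,15-diiodo-6,11-dimethylhexadeca-2,4,6,8,10,12,14-heptaene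
Product: 27 (2R,2′R)-2,2′-bis[(2E)-4-hydroxy-3-methylbut-2-en-1-yl]-β,β-carotene, via monocoupled nonaenyl iodide 26 (not isolated)
Conditions: 16 (2.3 equiv), Pd2(dba)3·CHCl3 (cat.), AsPh3 (cat.), BHT (trace), NMP–THF, 25 °C, Ar, dark; crystallisation
Reagents that add atoms: none
Why: Each C–I bond of 25 undergoes oxidative addition to Pd(0) with retention, the unhindered C8–Sn terminus of 16 transmetalates (helped by the weakly bound AsPh3 in polar NMP) and reductive elimination forges the C8–C9 sp2–sp2 bond with retention at both alkenes, so that the first cycle gives iodide 26, whose remaining C9′–I bond is joined to a second molecule of 16 in the same way to complete the conjugated undecaene. The closest known reaction type is the two-fold Stille coupling of a bifunctional polyene linchpin with two alkenyl partners, established for symmetrical carotenoids and retinoids. No ring is closed and no stereocentre is created: C2 and C2′ lie in the rings, four bonds from the reacting carbon, and are carried in unchanged from 16. Because both ends receive the same enantiomer only the C2-symmetric (2R,2′R) isomer can form, and any trace of the enantiomer of 16 is diverted mainly into the separable meso diastereomer, so the enantiomeric purity of 27 should exceed that of 16. The selectivities needed are cross- over homo-coupling and preservation of every E geometry; they are secured by the homotopic, equally reactive iodide termini of centrosymmetric 25 (no site selection is required), by placing tin on the sterically free CH (C8) and the halide on the methyl-bearing C9, and by neutral conditions at room temperature in the dark. The neutral medium tolerates both free allylic hydroxyl groups, so no protecting group has to be removed from the light-, acid- and oxygen-sensitive product.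

Compound list
1 | (1R,4R)-camphor (E)-oxime | CC1(C)[C@@H]2CC[C@@]1(C)/C(=N/O)C2 | starting material
2 | (1R,4R)-camphor (E)-oxime O-tosylate | CC1(C)[C@@H]2CC[C@@]1(C)/C(=N/OS(=O)(=O)c1ccc(C)cc1)C2 | intermediate
3 | [(1R)-2,2,3-trimethylcyclopent-3-en-1-yl]acetonitrile ((R)-α-campholenonitrile) | CC1=CC[C@H](CC#N)C1(C)C | intermediate
4 | (1,2,2-trimethyl-6,7,8-trioxabicyclo[3.2.1]octan-3-yl)acetonitrile, secondary ozonide of 3 (ring CH centre as in 3, ozonide carbons undefined) | CC12OOC(C[C@H](CC#N)C1(C)C)O2 | intermediate
5 | (3S)-4,4-dimethyl-5-oxo-3-(2-oxoethyl)hexanenitrile | O=CC[C@H](CC#N)C(C)(C)C(C)=O | intermediate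
6 | [(1S)-5-hydroxy-2,2-dimethyl-3-oxocyclohexyl]acetonitrile (carbinol centre undefined) | O=C1CC(O)C[C@H](CC#N)C1(C)C | intermediate
7 | [(1R)-2,2-dimethyl-3-oxocyclohex-4-en-1-yl]acetonitrile | O=C1C=CC[C@H](CC#N)C1(C)C | intermediate
8 | lithium (5R)-5-(cyanomethyl)-6,6-dimethylcyclohex-1-en-1-olate | [Li+].[O-]C1=CCC[C@H](CC#N)C1(C)C | intermediate
9 | [(1R,4RS)-2,2,4-trimethyl-3-oxocyclohexyl]acetonitrile | CC1CC[C@H](CC#N)C(C)(C)C1=O | intermediate
10 | potassium (5R)-5-(cyanomethyl)-2,6,6-trimethylcyclohex-1-en-1-olate | [K+].[O-]C1=C(C)CC[C@H](CC#N)C1(C)C | intermediate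
11 | (5R)-5-(cyanomethyl)-2,6,6-trimethylcyclohex-1-en-1-yl trifluoromethanesulfonate | CC1=C(OS(=O)(=O)C(F)(F)F)C(C)(C)[C@@H](CC#N)CC1 | intermediate
12 | N-(diisobutylaluminio)imine of aldehyde 13 | CC1=C(OS(=O)(=O)C(F)(F)F)C(C)(C)[C@@H](CC=N[Al](CC(C)C)CC(C)C)CC1 | intermediate
13 | (5R)-2,6,6-trimethyl-5-(2-oxoethyl)cyclohex-1-en-1-yl trifluoromethanesulfonate | CC1=C(OS(=O)(=O)C(F)(F)F)C(C)(C)[C@@H](CC=O)CC1 | intermediate
14 | ethyl (2E)-2-methyl-4-[(1R)-2,2,4-trimethyl-3-(trifluoromethylsulfonyloxy)cyclohex-3-en-1-yl]but-2-enoate | CC1=C(OS(=O)(=O)C(F)(F)F)C(C)(C)[C@@H](C/C=C(\C)C(=O)OCC)CC1 | intermediate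
15 | (5R)-5-[(2E)-4-hydroxy-3-methylbut-2-en-1-yl]-2,6,6-trimethylcyclohex-1-en-1-yl trifluoromethanesulfonate | CC1=C(OS(=O)(=O)C(F)(F)F)C(C)(C)[C@@H](C/C=C(\C)CO)CC1 | intermediate
16 | (2E)-2-methyl-4-{(1R)-2,2,4-trimethyl-3-[(E)-2-(tributylstannyl)ethenyl]cyclohex-3-en-1-yl}but-2-en-1-ol | CC1=C(/C=C/[Sn](CCCC)(CCCC)CCCC)C(C)(C)[C@@H](C/C=C(\C)CO)CC1 | intermediate
17 | but-2-yn-1-ol | CC#CCO | starting material
18 | (E)-3-[chlorobis(cyclopentadienyl)zirconio]but-2-en-1-yl chlorobis(cyclopentadienyl)zirconium alkoxide (Cp drawn σ-bound) | C/C(=C\CO[Zr](Cl)(C1C=CC=C1)C1C=CC=C1)[Zr](Cl)(C1C=CC=C1)C1C=CC=C1 | intermediate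
19 | (2E)-3-iodobut-2-en-1-ol | C/C(I)=C\CO | intermediate
20 | (2E)-1-bromo-3-iodobut-2-ene | C/C(I)=C\CBr | intermediate
21 | diethyl [(2E)-3-iodobut-2-en-1-yl]phosphonate | C/C(I)=C\CP(=O)(OCC)OCC | intermediate
22 | (2E,4E,6E)-2,7-dimethylocta-2,4,6-trienedial (C10 dialdehyde) | O=C/C(C)=C/C=C/C=C(C)/C=O | starting material
23 | sodium salt of the α-carbanion of 21 | [Na+].C/C(I)=C\[CH-]P(=O)(OCC)OCC | intermediate
24 | (2E,4E,6E,8E,10E)-11-iodo-2,7-dimethyldodeca-2,4,6,8,10-pentaenal | I/C(C)=C/C=C/C(C)=C/C=C/C=C(C)/C=O | intermediate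
25 | (2E,4E,6E,8E,10E,12E,14E)-2,15-diiodo-6,11-dimethylhexadeca-2,4,6,8,10,12,14-heptaene | I/C(C)=C/C=C/C(C)=C/C=C/C=C(C)/C=C/C=C(C)/I | intermediate
26 | (2E)-4-{(1R)-3-[(1E,3E,5E,7E,9E,11E,13E,15E)-16-iodo-3,7,12-trimethylheptadeca-1,3,5,7,9,11,13,15-octaen-1-yl]-2,2,4-trimethylcyclohex-3-en-1-yl}-2-methylbut-2-en-1-ol | CC1=C(/C=C/C(C)=C/C=C/C(C)=C/C=C/C=C(C)/C=C/C=C(C)/I)C(C)(C)[C@@H](C/C=C(\C)CO)CC1 | intermediate
27 | (2R,2′R)-2,2′-bis[(2E)-4-hydroxy-3-methylbut-2-en-1-yl]-β,β-carotene, all-E | CC1=C(/C=C/C(C)=C/C=C/C(C)=C/C=C/C=C(C)/C=C/C=C(C)/C=C/C2=C(C)CC[C@H](C/C=C(\C)CO)C2(C)C)C(C)(C)[C@@H](C/C=C(\C)CO)CC1 | target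

Total step count: 14. Longest linear sequence: 10 steps (steps 1–9 and 14).

Steps most likely to fail

1. Step 14. The heptaenyl diiodide may isomerise or decompose (light, palladium hydride traces) before both ends have reacted. The sequence may also stall after the first coupling, or the stannane may be consumed by oxidative homocoupling. Fallback: the cross-coupling is moved to a small, robust partner and the long polyene is finished by olefination instead. The fallback sets out from 16. Stille coupling with iodophosphonate 21 (same catalyst system) should give diethyl [(2E,4E)-5-{(5R)-5-[(2E)-4-hydroxy-3-methylbut-2-en-1-yl]-2,6,6-trimethylcyclohex-1-en-1-yl}-3-methylpenta-2,4-dien-1-yl]phosphonate F1. Deprotonation with NaHMDS (one extra equivalent for the hydroxyl group) is followed by a two-directional Horner–Wadsworth–Emmons reaction of two molecules with dialdehyde 22. This forms C11=C12 and C11′=C12′ and comes back to the route at 27.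

2. Step 9. Oxidative addition and transmetalation at the tetrasubstituted triflate, flanked by a quaternary carbon, may be too slow. The product may couple a second time, or tin may be lost by protodestannylation during purification. Fallback: a slim sp-carbon nucleophile is introduced first and the metal is added afterwards by hydrometalation. The fallback sets out from 15. Sonogashira coupling with ethynyltrimethylsilane (PdCl2(PPh3)2, CuI, Et3N, DMF) should give (2E)-2-methyl-4-{(1R)-2,2,4-trimethyl-3-[(trimethylsilyl)ethynyl]cyclohex-3-en-1-yl}but-2-en-1-ol F2. Treatment with K2CO3 in MeOH then gives (2E)-4-[(1R)-3-ethynyl-2,2,4-trimethylcyclohex-3-en-1-yl]-2-methylbut-2-en-1-ol F3. Palladium-catalysed syn-hydrostannation with Bu3SnH, directed to the terminal carbon by the bulky ring, comes back to the route at 16.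

3. Step 13. The delocalised γ-iodoallyl carbanion may lose the geometry of its C=C bond or expel iodide. The second olefination may remain incomplete, or Z isomers may form at the new double bonds. Fallback: the polarity of the olefination is reversed so that the alkenyl iodide is never part of a carbanion. The fallback sets out from 19 and 22. Oxidation of 19 with MnO2 gives (2E)-3-iodobut-2-enal F4. Dialdehyde 22 is reduced with NaBH4 to (2E,4E,6E)-2,7-dimethylocta-2,4,6-triene-1,8-diol F5. PBr3 converts this into (2E,4E,6E)-1,8-dibromo-2,7-dimethylocta-2,4,6-triene F6. Triethyl phosphite then gives tetraethyl [(2E,4E,6E)-2,7-dimethylocta-2,4,6-triene-1,8-diyl]bis(phosphonate) F7. Double Horner–Wadsworth–Emmons reaction of F7 with two molecules of F4 comes back to the route at 25.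

Further compounds
F1 | step 14 | diethyl [(2E,4E)-5-{(5R)-5-[(2E)-4-hydroxy-3-methylbut-2-en-1-yl]-2,6,6-trimethylcyclohex-1-en-1-yl}-3-methylpenta-2,4-dien-1-yl]phosphonate | CC1=C(/C=C/C(C)=C/CP(=O)(OCC)OCC)C(C)(C)[C@@H](C/C=C(\C)CO)CC1
F2 | step 9 | (2E)-2-methyl-4-{(1R)-2,2,4-trimethyl-3-[(trimethylsilyl)ethynyl]cyclohex-3-en-1-yl}but-2-en-1-ol | CC1=C(C#C[Si](C)(C)C)C(C)(C)[C@@H](C/C=C(\C)CO)CC1
F3 | step 9 | (2E)-4-[(1R)-3-ethynyl-2,2,4-trimethylcyclohex-3-en-1-yl]-2-methylbut-2-en-1-ol | CC1=C(C#C)C(C)(C)[C@@H](C/C=C(\C)CO)CC1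
F4 | step 13 | (2E)-3-iodobut-2-enal | C/C(I)=C\C=O
F5 | step 13 | (2E,4E,6E)-2,7-dimethylocta-2,4,6-triene-1,8-diol | OC/C(C)=C/C=C/C=C(C)/CO
F6 | step 13 | (2E,4E,6E)-1,8-dibromo-2,7-dimethylocta-2,4,6-triene | BrC/C(C)=C/C=C/C=C(C)/CBr
F7 | step 13 | tetraethyl [(2E,4E,6E)-2,7-dimethylocta-2,4,6-triene-1,8-diyl]bis(phosphonate) | CCOP(=O)(OCC)C/C(C)=C/C=C/C=C(C)/CP(=O)(OCC)OCC
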